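**Retrosynthetic overview**
1. The γ-lactone and the enal come last. Both arise from one double allylic oxidation of a 6β-angeloyloxy-8α,9α-dihydroxyelema-1,3,11(13)-triene (two isopropenyl groups), followed by MnO2.
2. The carbocycle is closed at C8–C9 by reductive ketyl (pinacol) coupling of an acyclic 1,6-dialdehyde. Two formyl carbons are joined and the cis-diol is set in the ring-forming step.
3. C6–C7 comes from Z-allylboration of an α-chiral aldehyde with the 1,4-diboration product of isoprene (sets C6 and C7).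
4. C5–C10 comes from an enantioselective boron Ireland–Claisen rearrangement of an (E)-allylic senecioate made from isoprene monoxide and senecioic acid (sets C5 and C10).
5. Ring order: cyclohexane first (step 9), γ-lactone second (step 11).

Locants: elemane numbering of the target is used for all compounds. C10 is the quaternary carbon (C14 methyl, C1=C2 vinyl). C5 bears C4(=C3)–C15, C6 bears the angelate, C7 bears C11(=C13)–C12, C8 bears the lactone O and C9 bears OH. β is the face of C14 and α is the face of the vinyl group.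

Assumption: the (R,R)-controller of step 2 is taken to give the (5S,10S) series; if the sense of induction is the opposite, its equally available (S,S)-enantiomer is used with no other change.

**Step 1**
Reactants: 1 2-ethenyl-2-methyloxirane (isoprene monoxide, racemic); 2 3-methylbut-2-enoic acid (senecioic acid)
Product: 4 (2E)-4-[(tert-butyldimethylsilyl)oxy]-3-methylbut-2-en-1-yl 3-methylbut-2-enoate, via hydroxy ester 3 (not isolated)
Conditions: Pd(PPh3)4 (2 mol %), THF, 0 °C to rt; then imidazole, TBSCl, DMF, rt; minor Z-isomer removed by chromatography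
Reagents that add atoms: tert-butyldimethylsilyl chloride, CC(C)(C)[Si](C)(C)Cl
Why: Tsuji–Trost-type 1,4-opening of a vinyl epoxide: zerovalent palladium ionises 1 to a π-allyl alkoxide that deprotonates 2, the carboxylate attacks the unhindered CH2 terminus, reversible re-ionisation of the allylic ester funnels the material to the more stable E-alkene (CH2OH trans to CH2O-acyl), and the freed primary alcohol is silylated in the same flask; no stereocentre is formed, but this E-geometry later fixes C10.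

**Step 2**
Reactants: 4 (2E)-4-[(tert-butyldimethylsilyl)oxy]-3-methylbut-2-en-1-yl 3-methylbut-2-enoate
Product: 7 (2S,3S)-3-{[(tert-butyldimethylsilyl)oxy]methyl}-3-methyl-2-(prop-1-en-2-yl)pent-4-enoic acid (5S,10S), via boron dienolate 5 (not isolated), via boron carboxylate 6 (not isolated)
Conditions: (1R,2R)-N,N'-bis{[3,5-bis(trifluoromethyl)phenyl]sulfonyl}-1,2-diphenylethane-1,2-diamine (1.1 equiv), BBr3 (1.1 equiv), CH2Cl2, rt, then evaporation; 4, Et3N, toluene/hexane, −78 °C, then −20 °C, 3 d; aqueous work-up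
Reagents that add atoms: none
Why: Enantioselective boron-enolate Ireland–Claisen rearrangement: the bromoborane made in the flask complexes the s-trans senecioate, Et3N removes a γ-proton to give the E(O) dienolate 5, and its [3,3] shift through a chair that holds the isopropenyl group axial and the CH2OTBS group of the E-alkene equatorial sets the C5/C10 relative configuration, while the C2-symmetric bis-sulfonamide ligand blocks one face of the dienolate and so sets the absolute configuration (5S,10S).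

**Step 3**
Reactants: 7 (2S,3S)-3-{[(tert-butyldimethylsilyl)oxy]methyl}-3-methyl-2-(prop-1-en-2-yl)pent-4-enoic acid
Product: 10 (2S,3S)-3-{[(tert-butyldimethylsilyl)oxy]methyl}-3-methyl-2-(prop-1-en-2-yl)pent-4-enal (5S,10S), via trimethylsilyl ester 8 (not isolated), via aluminium silyl acetal 9 (not isolated)
Conditions: Me3SiCl, Et3N, CH2Cl2, 0 °C; then i-Bu2AlH (1.1 equiv), −78 °C; aqueous tartrate work-up; used at once
Reagents that add atoms: none
Why: Partial reduction of a silyl ester with i-Bu2AlH: the crowded tetrahedral adduct 9 is stable at −78 °C and collapses to the aldehyde only on work-up, so neither over-reduction nor base-induced epimerisation or conjugation at C5 can occur and both stereocentres are kept.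

**Step 4**
Reactants: 11 2-methylbuta-1,3-diene (isoprene); 12 bis(pinacolato)diboron
Product: 13 (2Z)-2-methyl-1,4-bis(4,4,5,5-tetramethyl-1,3,2-dioxaborolan-2-yl)but-2-ene
Conditions: Pt(PPh3)4 (3 mol %), toluene, 80 °C
Reagents that add atoms: none
Why: Platinum-catalysed 1,4-diboration of a 1,3-diene, in which the s-cis-bound diene inserts into a Pt–B bond and reductive elimination from the resulting allyl platinum species delivers the second boron to the far terminus, giving only the Z-alkene.

**Step 5**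
Reactants: 10 (2S,3S)-aldehyde; 13 (2Z)-bis-boronate
Product: 15 (2S,3R,4S,5S)-5-{[(tert-butyldimethylsilyl)oxy]methyl}-5-methyl-2,4-di(prop-1-en-2-yl)-1-(4,4,5,5-tetramethyl-1,3,2-dioxaborolan-2-yl)hept-6-en-3-ol (7S,6R,5S,10S), via borate ester 14 (not isolated)
Conditions: 13 (1.5 equiv), toluene, 40 °C, 48 h; aq. NaHCO3 work-up
Reagents that add atoms: none
Why: Allylboration through a closed Zimmerman–Traxler chair: only the boron on C13 can pass its allyl unit on through the unhindered CH terminus C7, the Z-alkene places CH2Bpin axial and gives the 6,7-relationship (O-6 and C8 syn), and avoidance of a syn-pentane clash with that axial group puts H-5 inside and the quaternary C10 anti to the forming bond, which gives the anti-Felkin 5,6-relationship that the target needs.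

**Step 6**
Reactants: 15 homoallylic alcohol; 16 (2Z)-2-methylbut-2-enoic acid (angelic acid)
Product: 18 (2S,3R,4S,5S)-5-{[(tert-butyldimethylsilyl)oxy]methyl}-5-methyl-2,4-di(prop-1-en-2-yl)-1-(4,4,5,5-tetramethyl-1,3,2-dioxaborolan-2-yl)hept-6-en-3-yl (2Z)-2-methylbut-2-enoate, via mixed anhydride 17 (not isolated)
Conditions: 16, 2,4,6-Cl3C6H2COCl, Et3N, toluene, rt, 2 h; then 15, 80 °C, 24 h
Reagents that add atoms: none
Why: Yamaguchi-type mixed-anhydride esterification run without a nucleophilic catalyst, a known way to acylate hindered secondary alcohols with angelic acid without Z-to-E isomerisation; the alkyl boronate, the silyl ether and the four stereocentres are untouched and 80 °C is far below the onset of a Cope rearrangement of the 1,5-diene.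

**Step 7**
Reactants: 18 angelate boronate
Product: 20 (2R,3S,4S,5S)-1-hydroxy-5-(hydroxymethyl)-5-methyl-2,4-di(prop-1-en-2-yl)hept-6-en-3-yl (2Z)-2-methylbut-2-enoate (7R,6S,5S,10S), via silyl ether alcohol 19 (not isolated)
Conditions: 30% H2O2, aq. Na2CO3/NaHCO3 buffer (pH 9), THF, 0 °C to rt; Na2S2O3 quench; then 1 M H2SO4 to pH 1, rt
Reagents that add atoms: hydrogen peroxide, OO
Why: Oxidation of the primary alkylboronate by hydroperoxide (1,2-shift from boron to oxygen) followed by acid-catalysed hydrolysis of the primary silyl ether in the same flask; the mildly basic and then mildly acidic media leave the hindered conjugated ester in place and no stereocentre is involved (descriptors change only through priorities).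

**Step 8**
Reactants: 20 diol
Product: 21 (2S,3S,4S,5S)-5-formyl-5-methyl-1-oxo-2,4-di(prop-1-en-2-yl)hept-6-en-3-yl (2Z)-2-methylbut-2-enoate (7S,6S,5S,10S)
Conditions: Dess–Martin periodinane (2.5 equiv), CH2Cl2, 0 °C to rt; used crude
Reagents that add atoms: none
Why: Dess–Martin oxidation of both primary alcohols under non-basic conditions, which avoids loss of angelic acid by E1cB elimination and migration of the C11 double bond into conjugation, so C7 is not epimerised.

**Step 9 (key step)**
Reactants: 21 dialdehyde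
Product: 23 6β-[(2Z)-2-methylbut-2-enoyloxy]elema-1,3,11(13)-triene-8α,9α-diol (5S,6S,7R,8R,9S,10S), via samarium diolate 22 (not isolated)
Conditions: SmI2 (2.5 equiv, 0.1 M in THF), THF, −78 °C to −20 °C; aq. NaHCO3
Reagents that add atoms: none
Why: Samarium diiodide pinacol cyclisation: single-electron transfer turns the two formyl carbons, both normally electrophilic, into nucleophilic ketyls (reversed polarity at the carbonyl carbon) that couple while their oxygens are bridged by trivalent samarium, which enforces the cis-diol, and in the chair with the C5 and C7 isopropenyl groups equatorial the β,β-alternative would put O-8 syn-axial to both the C14 methyl and the C6 ester, so the 8α,9α-diol (8R,9S) is formed.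

**Step 10**
Reactants: 23 ring diol
Product: 24 6β-[(2Z)-2-methylbut-2-enoyloxy]elema-1,3,11(13)-triene-8α,9α,12,15-tetraol (5S,6S,7R,8R,9S,10S)
Conditions: SeO2 (0.4 equiv), t-BuOOH (5.5 M in decane, 4 equiv), CH2Cl2, 0 °C to rt; any enal already formed is carried on together with 24
Reagents that add atoms: tert-butyl hydroperoxide, CC(C)(C)OO (the oxygen is carried to carbon by SeO2, O=[Se]=O)
Why: Selenium dioxide allylic oxidation (ene reaction then [2,3]-sigmatropic shift, SeO2 recycled by t-BuOOH): only the two electron-rich 1,1-disubstituted alkenes carry reactive allylic methyl groups, the vinyl group has no allylic hydrogen, the angelate alkene is electron-poor and the C5 and C7 methine hydrogens are shielded, so both isopropenyl groups are hydroxylated at CH3 and no stereocentre changes.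

**Step 11**
Reactants: 24 tetraol
Product: 27 (3aS,4S,5R,6S,7S,7aR)-6-ethenyl-7-hydroxy-6-methyl-3-methylidene-2-oxo-5-(3-oxoprop-1-en-2-yl)octahydro-1-benzofuran-4-yl (2Z)-2-methylbut-2-enoate (elemane locants 5R,6S,7S,8R,9S,10S), via bis-enal 25 (not isolated), via lactol 26 (not isolated)
Conditions: activated MnO2 (30 equiv), CH2Cl2, rt
Reagents that add atoms: none
Why: Manganese dioxide oxidation of allylic alcohols: both primary allylic alcohols give enals, the C12 enal is trapped by the neighbouring equatorial 8α-hydroxyl as the trans-fused lactol 26, which as an allylic hemiacetal is oxidised on to the α-methylene-γ-lactone, while the non-allylic 9α-hydroxyl is inert, so no stereocentre is touched.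

**Compound list**
1 | 2-ethenyl-2-methyloxirane (isoprene monoxide, racemic) | CC1(C=C)CO1 | starting material
2 | 3-methylbut-2-enoic acid (senecioic acid) | CC(C)=CC(=O)O | starting material
3 | (2E)-4-hydroxy-3-methylbut-2-en-1-yl 3-methylbut-2-enoate | CC(C)=CC(=O)OC/C=C(C)/CO | intermediate
4 | (2E)-4-[(tert-butyldimethylsilyl)oxy]-3-methylbut-2-en-1-yl 3-methylbut-2-enoate | CC(C)=CC(=O)OC/C=C(C)/CO[Si](C)(C)C(C)(C)C | intermediate
5 | E(O) boron dienolate of 4 carrying the (4R,5R)-1,3-bis{[3,5-bis(trifluoromethyl)phenyl]sulfonyl}-4,5-diphenyl-1,3,2-diazaborolidin-2-yl group | C=C(C)/C=C(/OB1N(S(=O)(=O)c2cc(cc(c2)C(F)(F)F)C(F)(F)F)[C@H](c2ccccc2)[C@@H](c2ccccc2)N1S(=O)(=O)c1cc(cc(c1)C(F)(F)F)C(F)(F)F)OC/C=C(C)/CO[Si](C)(C)C(C)(C)C | intermediate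
6 | boron carboxylate of 7 (same diazaborolidinyl group on the carboxyl oxygen) | CC(C)(C)[Si](C)(C)OC[C@@](C)(C=C)[C@H](C(C)=C)C(=O)OB1N(S(=O)(=O)c2cc(cc(c2)C(F)(F)F)C(F)(F)F)[C@H](c2ccccc2)[C@@H](c2ccccc2)N1S(=O)(=O)c1cc(cc(c1)C(F)(F)F)C(F)(F)F | intermediate
7 | (2S,3S)-3-{[(tert-butyldimethylsilyl)oxy]methyl}-3-methyl-2-(prop-1-en-2-yl)pent-4-enoic acid | CC(C)(C)[Si](C)(C)OC[C@@](C)(C=C)[C@H](C(C)=C)C(=O)O | intermediate
8 | trimethylsilyl ester of 7 | CC(C)(C)[Si](C)(C)OC[C@@](C)(C=C)[C@H](C(C)=C)C(=O)O[Si](C)(C)C | intermediate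
9 | diisobutylaluminium trimethylsilyl acetal of 10 (acetal carbon unassigned) | CC(C)(C)[Si](C)(C)OC[C@@](C)(C=C)[C@H](C(C)=C)C(O[Si](C)(C)C)O[Al](CC(C)C)CC(C)C | intermediate
10 | (2S,3S)-3-{[(tert-butyldimethylsilyl)oxy]methyl}-3-methyl-2-(prop-1-en-2-yl)pent-4-enal | CC(C)(C)[Si](C)(C)OC[C@@](C)(C=C)[C@H](C(C)=C)C=O | intermediate
11 | 2-methylbuta-1,3-diene (isoprene) | C=CC(C)=C | starting material
12 | bis(pinacolato)diboron | CC1(C)OB(OC1(C)C)B1OC(C)(C)C(C)(C)O1 | starting material
13 | (2Z)-2-methyl-1,4-bis(4,4,5,5-tetramethyl-1,3,2-dioxaborolan-2-yl)but-2-ene | CC1(C)OB(C/C(C)=C\CB2OC(C)(C)C(C)(C)O2)OC1(C)C | intermediate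
14 | O-pinacolboryl (borate) ester of 15 | CC(C)(C)[Si](C)(C)OC[C@@](C)(C=C)[C@H](C(C)=C)[C@H](OB1OC(C)(C)C(C)(C)O1)[C@H](C(C)=C)CB1OC(C)(C)C(C)(C)O1 | intermediate
15 | (2S,3R,4S,5S)-5-{[(tert-butyldimethylsilyl)oxy]methyl}-5-methyl-2,4-di(prop-1-en-2-yl)-1-(pinacolboryl)hept-6-en-3-ol | CC(C)(C)[Si](C)(C)OC[C@@](C)(C=C)[C@H](C(C)=C)[C@H](O)[C@H](C(C)=C)CB1OC(C)(C)C(C)(C)O1 | intermediate
16 | (2Z)-2-methylbut-2-enoic acid (angelic acid) | C/C=C(/C)C(=O)O | starting material
17 | angelic 2,4,6-trichlorobenzoic anhydride | C/C=C(/C)C(=O)OC(=O)c1c(Cl)cc(Cl)cc1Cl | intermediate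
18 | 6-O-angelate of 15 | CC(C)(C)[Si](C)(C)OC[C@@](C)(C=C)[C@H](C(C)=C)[C@H](OC(=O)/C(C)=C\C)[C@H](C(C)=C)CB1OC(C)(C)C(C)(C)O1 | intermediate
19 | (2R,3S,4S,5S)-5-{[(tert-butyldimethylsilyl)oxy]methyl}-1-hydroxy-5-methyl-2,4-di(prop-1-en-2-yl)hept-6-en-3-yl (2Z)-2-methylbut-2-enoate | CC(C)(C)[Si](C)(C)OC[C@@](C)(C=C)[C@H](C(C)=C)[C@H](OC(=O)/C(C)=C\C)[C@H](C(C)=C)CO | intermediate
20 | (2R,3S,4S,5S)-1-hydroxy-5-(hydroxymethyl)-5-methyl-2,4-di(prop-1-en-2-yl)hept-6-en-3-yl (2Z)-2-methylbut-2-enoate | OC[C@@](C)(C=C)[C@H](C(C)=C)[C@H](OC(=O)/C(C)=C\C)[C@H](C(C)=C)CO | intermediate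
21 | (2S,3S,4S,5S)-5-formyl-5-methyl-1-oxo-2,4-di(prop-1-en-2-yl)hept-6-en-3-yl (2Z)-2-methylbut-2-enoate | O=C[C@@](C)(C=C)[C@H](C(C)=C)[C@H](OC(=O)/C(C)=C\C)[C@H](C(C)=C)C=O | intermediate
22 | 8,9-bis(diiodosamarium) alkoxide of 23 | C=C[C@]1(C)[C@H](O[Sm](I)I)[C@H](O[Sm](I)I)[C@@H](C(C)=C)[C@@H](OC(=O)/C(C)=C\C)[C@H]1C(C)=C | intermediate
23 | 6β-angeloyloxyelema-1,3,11(13)-triene-8α,9α-diol (5S,6S,7R,8R,9S,10S) | C=C[C@]1(C)[C@H](O)[C@H](O)[C@@H](C(C)=C)[C@@H](OC(=O)/C(C)=C\C)[C@H]1C(C)=C | intermediate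
24 | 6β-angeloyloxyelema-1,3,11(13)-triene-8α,9α,12,15-tetraol (5S,6S,7R,8R,9S,10S) | C=C[C@]1(C)[C@H](O)[C@H](O)[C@@H](C(=C)CO)[C@@H](OC(=O)/C(C)=C\C)[C@H]1C(=C)CO | intermediate
25 | 6β-angeloyloxy-8α,9α-dihydroxyelema-1,3,11(13)-triene-12,15-dial (5R,6S,7R,8R,9S,10S) | C=C[C@]1(C)[C@H](O)[C@H](O)[C@@H](C(=C)C=O)[C@@H](OC(=O)/C(C)=C\C)[C@H]1C(=C)C=O | intermediate
26 | 8α,12-lactol of 25 (C12 epimers; 5R,6S,7S,8R,9S,10S) | C=C[C@]1(C)[C@H](O)[C@@H]2OC(O)C(=C)[C@H]2[C@@H](OC(=O)/C(C)=C\C)[C@H]1C(=C)C=O | intermediate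
27 | CNP0277836.2, 6β-angeloyloxy-9α-hydroxy-15-oxoelema-1,3,11(13)-trien-8α,12-olide (5R,6S,7S,8R,9S,10S) | C=C[C@]1(C)[C@H](O)[C@@H]2OC(=O)C(=C)[C@H]2[C@@H](OC(=O)/C(C)=C\C)[C@H]1C(=C)C=O | target

**Total step count:** 11. **Longest linear sequence:** 10 (steps 1–3 and 5–11; step 4 is a one-step side branch).

**Three steps most likely to fail**

Step 2. The bromoborane may attack the silyl ether, and the geometry or facial bias of a dienolate may be poorer than for simple ester enolates. The fallback gives up reagent control in favour of resolution. It sets out from 4 and comes back at 7. Compound 4 is rearranged as its achiral dicyclohexylboron dienolate F1 (c-Hex2BOTf, Et3N, toluene, −78 °C to rt; same E(O) geometry and chair). Work-up gives the racemic acid F2. This is resolved by crystallising the 1-phenylethylammonium salt F3 of the (2S,3S)-acid (amine enantiomer giving the less soluble salt with this acid), and acidification gives 7.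

Step 6. The C6 hydroxyl is flanked by two branched carbons, so acylation with the isomerisation-prone angelic acid may stall. The fallback builds the Z-alkene on the ester instead of bringing it in. It sets out from 15 and comes back at 18. Compound 15 is acylated with 2-[bis(2,2,2-trifluoroethoxy)phosphoryl]propanoic acid (dicyclohexylcarbodiimide, DMAP, where forcing conditions carry no isomerisation risk) to give the phosphonopropionate ester F4. A Still–Gennari olefination with acetaldehyde (KN(SiMe3)2, 18-crown-6, THF, −78 °C) then gives 18.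

Step 9. The β-acyloxy dialdehyde 21 may lose angelic acid before it cyclises. The ketyls may also be diverted by the enoate, by a 1,2-vinyl shift or by the C4 alkene. The fallback postpones the ester and closes the ring on a more robust substrate. It sets out from 15 and comes back at 23.
- Compound 15 is silylated at O-6 (TBSOTf, 2,6-lutidine) to the bis-silyl ether boronate F5.
- H2O2 at pH 9 gives the bis-silyl ether alcohol F6.
- Brief treatment with dilute H2SO4 removes only the primary silyl group and gives the 6-O-silyl diol F7.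
- Dess–Martin oxidation gives the β-silyloxy dialdehyde F8, which has no carboxylate leaving group and no enoate.
- SmI2 closes it to the 6β-silyloxy-8α,9α-diol F9.
- 2,2-Dimethoxypropane/PPTS gives the acetonide silyl ether F10.
- Bu4NF gives the acetonide alcohol F11.
- Mixed anhydride 17 (toluene, 90 °C) gives the acetonide angelate F12.
- 80% aqueous acetic acid frees 23.

**Further compounds**
F1 | step 2 | dicyclohexylboron E(O) dienolate of 4 | C=C(C)/C=C(/OB(C1CCCCC1)C1CCCCC1)OC/C=C(C)/CO[Si](C)(C)C(C)(C)C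
F2 | step 2 | racemic acid, (2S,3S)- and (2R,3R)-3-{[(tert-butyldimethylsilyl)oxy]methyl}-3-methyl-2-(prop-1-en-2-yl)pent-4-enoic acid 1:1 | CC(C)(C)[Si](C)(C)OC[C@@](C)(C=C)[C@H](C(C)=C)C(=O)O.CC(C)(C)[Si](C)(C)OC[C@](C)(C=C)[C@@H](C(C)=C)C(=O)O
F3 | step 2 | 1-phenylethylammonium salt of the (2S,3S)-acid (the single amine enantiomer is drawn without its configuration) | CC(C)(C)[Si](C)(C)OC[C@@](C)(C=C)[C@H](C(C)=C)C(=O)O.CC(N)c1ccccc1
F4 | step 6 | 6-O-{2-[bis(2,2,2-trifluoroethoxy)phosphoryl]propanoyl} derivative of 15 (phosphonate α-carbon unassigned) | CC(C)(C)[Si](C)(C)OC[C@@](C)(C=C)[C@H](C(C)=C)[C@H](OC(=O)C(C)P(=O)(OCC(F)(F)F)OCC(F)(F)F)[C@H](C(C)=C)CB1OC(C)(C)C(C)(C)O1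
F5 | step 9 | 6-O-tert-butyldimethylsilyl ether of 15 | CC(C)(C)[Si](C)(C)OC[C@@](C)(C=C)[C@H](C(C)=C)[C@H](O[Si](C)(C)C(C)(C)C)[C@H](C(C)=C)CB1OC(C)(C)C(C)(C)O1
F6 | step 9 | 6,9-bis-O-silyl C8 primary alcohol | CC(C)(C)[Si](C)(C)OC[C@@](C)(C=C)[C@H](C(C)=C)[C@H](O[Si](C)(C)C(C)(C)C)[C@H](C(C)=C)CO
F7 | step 9 | 6-O-silyl 8,9-diol (acyclic) | OC[C@@](C)(C=C)[C@H](C(C)=C)[C@H](O[Si](C)(C)C(C)(C)C)[C@H](C(C)=C)CO
F8 | step 9 | 6-O-silyl 8,9-dialdehyde | O=C[C@@](C)(C=C)[C@H](C(C)=C)[C@H](O[Si](C)(C)C(C)(C)C)[C@H](C(C)=C)C=O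
F9 | step 9 | 6β-(tert-butyldimethylsilyloxy)elema-1,3,11(13)-triene-8α,9α-diol | C=C[C@]1(C)[C@H](O)[C@H](O)[C@@H](C(C)=C)[C@@H](O[Si](C)(C)C(C)(C)C)[C@H]1C(C)=C
F10 | step 9 | 8α,9α-O-isopropylidene derivative of F9 | C=C[C@]1(C)[C@@H]2OC(C)(C)O[C@@H]2[C@@H](C(C)=C)[C@@H](O[Si](C)(C)C(C)(C)C)[C@H]1C(C)=C
F11 | step 9 | 8α,9α-O-isopropylidene-elema-1,3,11(13)-trien-6β-ol | C=C[C@]1(C)[C@@H]2OC(C)(C)O[C@@H]2[C@@H](C(C)=C)[C@@H](O)[C@H]1C(C)=C
F12 | step 9 | 8α,9α-O-isopropylidene derivative of 23 | C=C[C@]1(C)[C@@H]2OC(C)(C)O[C@@H]2[C@@H](C(C)=C)[C@@H](OC(=O)/C(C)=C\C)[C@H]1C(C)=C
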